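I wanted to know how the flasks, alike except in catalyst, rank in target at 3.0 d and at 15 h, and how much the first and the last hold.

| setting | midnight | autumn | amber | red | grey | blue | green |
|---|---|---|---|---|---|---|---|
| starting material | 0.50 M | 0.50 M | 0.50 M | 0.50 M | 0.50 M | 0.50 M | 0.50 M |
| protic impurity | 0.10 M | 0.10 M | 0.100 M | 0.100 M | 0.100 M | 0.100 M | 0.100 M |
| catalyst | 12 mM | 160 mM | 20 mM | 40 mM | 55 mM | 200 mM | 15 mM |
| remark | run made earlier | run made earlier |  |  |  |  |  |
| time |  |  | 3.0 d | 3.0 d | 3.0 d | 3.0 d | 3.0 d |

| run | time / h | target / % |
|---|---|---|
| midnight | 2.50 | 6.2 |
| midnight | 8.00 | 13.1 |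
| midnight | 15.0 | 19.3 |
| midnight | 20.0 | 16.1 |
| midnight | 30.0 | 19.1 |
| midnight | 40.0 | 20.1 |
| midnight | 48.0 | 21.1 |
| autumn | 8.00 | 73.8 |
| autumn | 15.0 | 74.5 |
| autumn | 20.0 | 74.5 |
| autumn | 30.0 | 74.9 |
| autumn | 40.0 | 75.2 |
| autumn | 48.0 | 72.7 |

(readings scatter by 1 percentage point)

- in a conversion other conformer counts as not yet reacted

- ranking by amount of target, in percent of the starting material charged, from high to low, at 3.0 d (amber / red / grey / blue / green)
- the same order at 15 h (amber / red / grey / blue / green)
- the amount of target, in percent of the starting material charged of the flask you put first, at 3.0 d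
- the amount of target, in percent of the starting material charged of the flask you put last, at 3.0 d

Both earlier runs level off, midnight at 20.1% and autumn at 74.3% over their last 3 readings. So I followed one molecule of starting material to a fork, supposing that it goes through the catalyst to target or leaves by a branch that needs no catalyst. If the first branch alone scales with [catalyst], the odds of target are a selectivity factor φ, [catalyst] divided by a fixed level, and the share of target is φ/(1+φ). Midnight puts that level at 47.7 mM and autumn at 55.4 mM, and I took their mean, 51.6 mM, as the half-share level, the [catalyst] that gives a molecule even odds.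

Was one number enough? Autumn's level set into midnight gives 17.8%, a miss of 2.3 percentage points against a scatter of 1 point per reading, so I trusted it for the order and for amounts to within that miss. Blue has φ = 3.88 and green 0.291, which gave me 79.5% and 22.5%, with blue first, then grey, red, amber and green. Midnight read 19.3% at 15.0 h and 16.1% at 20.0 h against its level of 20.1%, and green holds more catalyst than midnight, so I kept that order at 15 h.

The forecast gave blue > grey > red > amber > green at 3.0 d and blue > grey > red > amber > green at 15 h, with 74.7% and 25.5%, on its reading that “the impurity apparently kills the catalyst stoichiometrically while it turns over”. My order was the same, but my figure for the first flask was higher than the forecast's and my figure for the last lower.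

The flasks came out as blue > grey > red > amber > green at 3.0 d and blue > grey > red > amber > green at 15 h, the forecast's order, with blue at 77.7% and green at 24.1%.

    starting material + catalyst → catalyst + target (k = 3.50 L mol⁻¹ h⁻¹)
    catalyst + other conformer → catalyst + isomer of the product (k = 340 L mol⁻¹ h⁻¹)
    2 starting material → homo dimer (k = 0.360 L mol⁻¹ h⁻¹)
    starting material ⇌ other conformer (K = 0.580, k = 0.0330 h⁻¹)
    other conformer + protic impurity → quenched substrate (k = 1.10 L mol⁻¹ h⁻¹)

In blue at 3.00 d the branch that φ lumps together stood apart as homo dimer, 18.7% with each counted as two molecules of starting material, isomer of the product, 3.65%, and quenched substrate, 0.00591%. Set into the same flask as blue with 0.080 M of catalyst, the half-share level 51.6 mM gives 60.8%, and that flask holds 59.6% at 3.00 d.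

The readings stem from a simulated flask on assumed constants, noise included.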